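**Retrosynthetic overview**

1. Target 25 comes from the (E)-Δ11,12 macrocycle 24 by a reagent-controlled Shi epoxidation, so the oxirane is the last ring formed.
2. 24 comes from seco-diene 23 by ring-closing metathesis across C11=C12; the 14-membered carbocycle is the second ring, closed onto the finished δ-lactone. Enabling feature: the two oxirane carbons (the epoxide CH, C11, and the methyl-bearing epoxide C, C12) are a masked E-trisubstituted alkene. Each is flanked by a CH2CH2 unit of the 14-membered ring and lies at least three bonds from every stereocentre and from the six-membered lactone ring, so a vinyl and a methylidene terminus suffice.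
3. 23 comes from aldehyde 16 and 2-iodohexa-1,5-diene 19 (C7–C8, Nozaki–Hiyama–Kishi); C7 is then set by oxidation and CBS reduction.
4. 16 comes from epoxy diol 10: C5–C6 by acetylide opening, then the δ-lactone (first ring) by oxidative lactonisation with equilibration at C15. 10 comes from enone 8, with C3 set by CBS reduction and C4 relayed by hydroxyl-directed epoxidation.
5. 8 comes from (R)-limonene 1, which supplies the C1 stereocentre and C2, C3, C12–C17 and C20, via hydroboration, ozonolysis, a temporary lactone, methylenation and isopropenyl addition.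

Key step: step 17

Numbering used for locants: lactone ring C1(H)–C2H2–C3(H)–O–C16(=O)–C15(H)CH3; carbocycle C1–C14 with C4(CH3)OH, C7(H)OH, C8(=CH2), oxirane C11(H)–C12(CH3).

Assumption: compounds 2–13 are carried as mixtures of both epimers at C15 (left undefined in their SMILES); this centre is converged to 15S by equilibration in step 9. Compounds 4, 5 and 12 are also mixtures at their acetal carbons, and 20 is a mixture at C7.

**Route**

Step 1
Reactants: 1 (R)-(+)-limonene
Product: 3 2-[(1R)-4-methylcyclohex-3-en-1-yl]propan-1-ol, via B-alkyl-9-BBN 2 (not isolated)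
Conditions: 9-BBN (1.05 equiv), THF, 0 °C to rt; then NaOH, H2O2, 0 °C to rt
Reagents that add atoms: 9-BBN, B1C2CCCC1CCC2 (boron unit, in 2 only); hydrogen peroxide, OO (hydroxyl oxygen of 3)
Why: Hydroboration–oxidation, in which the bulky borane adds anti-Markovnikov to the unhindered 1,1-disubstituted exocyclic olefin and leaves the trisubstituted ring olefin untouched; the new C15 centre is formed without control and is corrected in step 9.

Step 2
Reactants: 3 2-[(1R)-4-methylcyclohex-3-en-1-yl]propan-1-ol
Product: 5 4-[(4R)-2-hydroxy-5-methyloxan-4-yl]butan-2-one (keto lactol), via secondary ozonide 4 (not isolated)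
Conditions: O3, CH2Cl2, −78 °C; then Me2S, −78 °C to rt
Reagents that add atoms: ozone, [O-][O+]=O
Why: Ozonolysis with reductive work-up cleaves the only C=C into the C12 methyl ketone and the C3 aldehyde, and the aldehyde is trapped at once by the C16 hydroxyl as a six-membered lactol, so the two carbonyls emerge differentiated.

Step 3
Reactants: 5 keto lactol
Product: 6 (4R)-5-methyl-4-(3-oxobutyl)oxan-2-one
Conditions: TEMPO (10 mol%), PhI(OAc)2 (1.3 equiv), CH2Cl2, rt
Reagents that add atoms: none
Why: Oxoammonium (TEMPO/PhI(OAc)2) oxidation of a lactol to the lactone leaves the ketone untouched and turns C3 into an acyl donor while masking the C16 hydroxyl in a temporary ring.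

Step 4
Reactants: 6 (4R)-5-methyl-4-(3-oxobutyl)oxan-2-one
Product: 7 (4R)-5-methyl-4-(3-methylbut-3-en-1-yl)oxan-2-one
Conditions: Ph3PCH3Br (1.3 equiv), KHMDS (1.25 equiv), THF, 0 °C; then 6, −78 to 0 °C
Reagents that add atoms: methyltriphenylphosphonium bromide, C[P+](c1ccccc1)(c1ccccc1)c1ccccc1.[Br-]
Why: Wittig methylenation, in which the non-stabilised ylide reacts with the methyl ketone far faster than with the lactone carbonyl, installs the C12 methylidene terminus needed for the ring closure.

Step 5
Reactants: 7 (4R)-5-methyl-4-(3-methylbut-3-en-1-yl)oxan-2-one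
Product: 8 (5R)-7-hydroxy-2,6-dimethyl-5-(3-methylbut-3-en-1-yl)hept-1-en-3-one
Conditions: 2-bromopropene (1.3 equiv), t-BuLi (2.6 equiv), Et2O, −78 °C; then 7, THF, −78 °C; aq. NH4Cl
Reagents that add atoms: 2-propenyllithium, [Li]C(C)=C (made in the flask from 2-bromopropene, CC(Br)=C)
Why: Mono-addition of an alkenyllithium to a δ-lactone, where the lithium hemiketal alkoxide is stable at −78 °C and collapses only on quench, opens the temporary ring to the C3 isopropenyl ketone (C3–C4 bond) and frees the C16 hydroxyl.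

Step 6
Reactants: 8 hydroxy enone
Product: 9 (3R,5R)-2,6-dimethyl-5-(3-methylbut-3-en-1-yl)hept-1-ene-3,7-diol
Conditions: (S)-Me-CBS (0.3 equiv), catecholborane (3 equiv), toluene, −78 °C; MeOH, then aq. NaOH work-up
Reagents that add atoms: none
Why: Corey–Bakshi–Shibata reduction, in which the α-branched alkenyl group acts as the large substituent and the CH2 chain as the small one, so the (S)-oxazaborolidine should deliver the 3R carbinol under reagent control, while catecholborane at −78 °C does not hydroborate the olefins.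

Step 7
Reactants: 9 (3R,5R)-diol
Product: 10 (1R,3R)-4-methyl-3-(3-methylbut-3-en-1-yl)-1-[(2S)-2-methyloxiran-2-yl]pentane-1,5-diol
Conditions: VO(acac)2 (5 mol%), t-BuOOH (1.5 equiv, decane), CH2Cl2, 0 °C to rt
Reagents that add atoms: tert-butyl hydroperoxide, CC(C)(C)OO
Why: Hydroxyl-directed vanadium-catalysed epoxidation touches only the allylic olefin, and for a 2-substituted allylic alcohol the transition state that avoids A(1,2) strain between the C4 methyl and the carbinol substituent gives the erythro (3R,4S) epoxy alcohol, so C4 is relayed from C3.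

Step 8
Reactants: 10 epoxy diol
Product: 11 (4S,5R,7R)-4,8-dimethyl-7-(3-methylbut-3-en-1-yl)non-1-yne-4,5,9-triol
Conditions: lithium acetylide–ethylenediamine complex (6 equiv), DMSO, rt; aq. NH4Cl
Reagents that add atoms: lithium acetylide–ethylenediamine complex, [Li]C#C.NCCN
Why: SN2 opening of a 2,2-disubstituted oxirane by acetylide occurs at the unsubstituted CH2 (C5), giving the C4 tertiary alcohol without touching C4, and Payne rearrangement is suppressed because it would need attack at the quaternary C4.

Step 9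
Reactants: 11 alkyne triol
Product: 14 (3S,4R,6R)-6-[(2S)-2-hydroxypent-4-yn-2-yl]-3-methyl-4-(3-methylbut-3-en-1-yl)oxan-2-one, via hydroxy lactol 12 (not isolated), via C15-epimeric lactones 13 (not isolated)
Conditions: TEMPO (20 mol%), PhI(OAc)2 (2.5 equiv), CH2Cl2, rt; aq. Na2S2O3 work-up; then DBU (0.5 equiv), toluene, 80 °C
Reagents that add atoms: none
Why: TEMPO/PhI(OAc)2 oxidative lactonisation of the 1,5-diol oxidises the primary C16 alcohol selectively, the aldehyde is captured by the C3 hydroxyl as the lactol (which also removes the free 1,2-diol) and is oxidised on to the δ-lactone; base equilibration α to the carbonyl then funnels both C15 epimers to the all-equatorial 15S lactone, C15 being controlled thermodynamically by C1 and C3.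

Step 10
Reactants: 14 lactone
Product: 15 (3S,4R,6R)-3-methyl-4-(3-methylbut-3-en-1-yl)-6-[(2S)-2-(triethylsilyloxy)pent-4-yn-2-yl]oxan-2-one
Conditions: TESOTf (1.5 equiv), 2,6-lutidine (3 equiv), CH2Cl2, −78 to 0 °C
Reagents that add atoms: triethylsilyl trifluoromethanesulfonate, CC[Si](CC)(CC)OS(=O)(=O)C(F)(F)F
Why: Silylation of the tertiary alcohol with a silyl triflate and a hindered base keeps the C4 oxygen from closing onto the C7 aldehyde as a five-membered lactol in the next steps.

Step 11
Reactants: 15 silyl ether alkyne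
Product: 16 (4S)-4-[(2R,4R,5S)-5-methyl-4-(3-methylbut-3-en-1-yl)-6-oxooxan-2-yl]-4-(triethylsilyloxy)pentanal
Conditions: CpRu(MeCN)3PF6 (5 mol%), 5,5′-bis(trifluoromethyl)-2,2′-bipyridine (5 mol%), NMP/H2O 4:1, 25–40 °C
Reagents that add atoms: water, O
Why: Ruthenium-catalysed anti-Markovnikov hydration of a terminal alkyne through a Ru-vinylidene gives the aldehyde at C7 under neutral conditions that should spare the lactone, the silyl ether and the 1,1-disubstituted olefin.

Step 12
Reactants: 17 hex-1-en-5-yne
Product: 19 2-iodohexa-1,5-diene, via iodoalkenyl-9-BBN 18 (not isolated)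
Conditions: B-iodo-9-BBN (1.1 equiv), pentane, −20 to 0 °C; then AcOH, 0 °C to rt
Reagents that add atoms: B-iodo-9-BBN, IB1C2CCCC1CCC2
Why: Haloboration–protonolysis: syn Markovnikov addition of B–I to the terminal alkyne (iodine on the internal carbon) is much faster than any reaction at the alkene, and acetic acid cleaves the alkenyl C–B bond to leave the 2-iodo-1-alkene.

Step 13
Reactants: 16 aldehyde; 19 2-iodohexa-1,5-diene
Product: 20 (3S,4R,6R)-6-[(2S)-5-hydroxy-6-methylidene-2-(triethylsilyloxy)dec-9-en-2-yl]-3-methyl-4-(3-methylbut-3-en-1-yl)oxan-2-one (both C7 epimers)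
Conditions: CrCl2 (4 equiv), NiCl2 (2 mol%), 19 (2 equiv), DMF, rt
Reagents that add atoms: none
Why: Nozaki–Hiyama–Kishi coupling, in which the alkenylchromium(III) species adds to the aldehyde only and leaves the lactone alone, forms the C7–C8 bond and the 2-methylidene carbinol motif; the C7 centre is not controlled here and is reset in steps 14 and 15.

Step 14
Reactants: 20 C7-epimeric allylic alcohols
Product: 21 (3S,4R,6R)-3-methyl-4-(3-methylbut-3-en-1-yl)-6-[(2S)-6-methylidene-5-oxo-2-(triethylsilyloxy)dec-9-en-2-yl]oxan-2-one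
Conditions: Dess–Martin periodinane (1.3 equiv), NaHCO3, CH2Cl2, 0 °C to rt
Reagents that add atoms: none
Why: Dess–Martin oxidation of a secondary allylic alcohol converges both C7 epimers on one α-methylidene ketone under buffered, non-basic conditions.

Step 15
Reactants: 21 enone
Product: 22 (3S,4R,6R)-6-[(2S,5R)-5-hydroxy-6-methylidene-2-(triethylsilyloxy)dec-9-en-2-yl]-3-methyl-4-(3-methylbut-3-en-1-yl)oxan-2-one
Conditions: (S)-Me-CBS (0.5 equiv), catecholborane (2 equiv), toluene, −78 °C; MeOH, pH 7 buffer
Reagents that add atoms: none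
Why: Corey–Bakshi–Shibata reduction with the 2-substituted vinyl group as the large and the C6 methylene as the small substituent should give the 7R carbinol under reagent control, and the lactone is not reduced by catecholborane at −78 °C.

Step 16
Reactants: 22 (7R)-carbinol silyl ether
Product: 23 (3S,4R,6R)-6-[(2S,5R)-2,5-dihydroxy-6-methylidenedec-9-en-2-yl]-3-methyl-4-(3-methylbut-3-en-1-yl)oxan-2-one
Conditions: HF·pyridine, pyridine, THF, 0 °C to rt
Reagents that add atoms: none
Why: Fluoride-mediated cleavage of the tertiary triethylsilyl ether under buffered conditions frees the C4 hydroxyl before ring closure, so that no protecting group remains after the key step.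

Step 17
Reactants: 23 seco-diene diol
Product: 24 (1R,3R,4S,7R,11E,15S)-4,7-dihydroxycembra-8(19),11-dien-16,3-olide
Conditions: Grubbs II (2 × 7.5 mol%), 1,4-benzoquinone (15 mol%), toluene (1 mM), 80 °C
Reagents that add atoms: none
Why: Ring-closing olefin metathesis: the Ru carbene loads on the monosubstituted C11 vinyl group, adds intramolecularly across the 1,1-disubstituted C12 methylidene and expels ethylene, creating the C11=C12 bond. The closest known reaction type is macrocyclic RCM with second-generation Ru–NHC catalysts that joins a vinyl and an isopropenyl-type terminus into a trisubstituted olefin in 14- to 16-membered rings. The one ring closed is the 14-membered carbocycle, closed by macrocyclisation under high dilution onto the preformed six-membered lactone. No stereocentre is created; the stereochemical element is the olefin geometry, expected to be E because in a 14-membered ring the E-trisubstituted olefin (C10 anti to C13, the cembrane geometry) avoids the transannular strain of the Z isomer. The step needs site selectivity among three olefins and cyclisation over oligomerisation: the C8 methylidene is a hindered allylic-alcohol 1,1-disubstituted olefin whose only closures would be a cyclobutene or a tetrasubstituted 11-membered olefin, so it stays a spectator, and 1 mM concentration with portionwise catalyst favours ring closure. All five stereocentres of 23 lie at least three bonds from the reacting carbons, and the free hydroxyls and the lactone are tolerated by the catalyst, benzoquinone suppressing Ru–H isomerisation of the allylic alcohol.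

Step 18
Reactants: 24 macrocyclic (E)-olefin
Product: 25 (1R,3R,4S,7R,11S,12S,15S)-11,12-epoxy-4,7-dihydroxycembr-8(19)-en-16,3-olide (CNP0262409.1)
Conditions: L-fructose-derived Shi ketone (ent-Shi ketone, 1.0 equiv in portions, regenerated), Oxone (1.5 equiv), NaHCO3, aq. Na2EDTA, MeCN/DMM, 0 °C, pH 7.5–8
Reagents that add atoms: Oxone (potassium peroxymonosulfate), [K+].[O-]S(=O)(=O)OO
Why: Shi asymmetric epoxidation (chiral dioxirane, spiro transition state): the electron-rich E-trisubstituted C11=C12 olefin reacts much faster than the 1,1-disubstituted C8 methylidene, the enantiomer of the ketone that gives R,R-epoxides from E-olefins should deliver oxygen to the face that gives the 11S,12S trans-oxirane under reagent control, and the near-neutral pH spares the lactone.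

**Compound list**

1 | (R)-(+)-limonene | CC1=CC[C@@H](CC1)C(C)=C | starting material
2 | 9-{2-[(1R)-4-methylcyclohex-3-en-1-yl]propyl}-9-borabicyclo[3.3.1]nonane | CC1=CC[C@@H](CC1)C(C)CB1C2CCCC1CCC2 | intermediate
3 | 2-[(1R)-4-methylcyclohex-3-en-1-yl]propan-1-ol (C15 epimers) | CC1=CC[C@@H](CC1)C(C)CO | intermediate
4 | secondary ozonide of 3 (1,2,4-trioxolane bridging the former ring olefin carbons) | CC12OOC(O1)C[C@H](C(C)CO)CC2 | intermediate
5 | 4-[(4R)-2-hydroxy-5-methyloxan-4-yl]butan-2-one | OC1C[C@@H](CCC(C)=O)C(C)CO1 | intermediate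
6 | (4R)-5-methyl-4-(3-oxobutyl)oxan-2-one | O=C1C[C@@H](CCC(C)=O)C(C)CO1 | intermediate
7 | (4R)-5-methyl-4-(3-methylbut-3-en-1-yl)oxan-2-one | O=C1C[C@@H](CCC(C)=C)C(C)CO1 | intermediate
8 | (5R)-7-hydroxy-2,6-dimethyl-5-(3-methylbut-3-en-1-yl)hept-1-en-3-one | CC(=C)C(=O)C[C@@H](CCC(C)=C)C(C)CO | intermediate
9 | (3R,5R)-2,6-dimethyl-5-(3-methylbut-3-en-1-yl)hept-1-ene-3,7-diol | CC(=C)[C@H](O)C[C@@H](CCC(C)=C)C(C)CO | intermediate
10 | (1R,3R)-4-methyl-3-(3-methylbut-3-en-1-yl)-1-[(2S)-2-methyloxiran-2-yl]pentane-1,5-diol | C[C@]1(CO1)[C@H](O)C[C@@H](CCC(C)=C)C(C)CO | intermediate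
11 | (4S,5R,7R)-4,8-dimethyl-7-(3-methylbut-3-en-1-yl)non-1-yne-4,5,9-triol | C#CC[C@](C)(O)[C@H](O)C[C@@H](CCC(C)=C)C(C)CO | intermediate
12 | (2S)-2-[(2R,4R)-6-hydroxy-5-methyl-4-(3-methylbut-3-en-1-yl)oxan-2-yl]pent-4-yn-2-ol (lactol) | C#CC[C@](C)(O)[C@H]1C[C@@H](CCC(C)=C)C(C)C(O)O1 | intermediate
13 | (4R,6R)-6-[(2S)-2-hydroxypent-4-yn-2-yl]-3-methyl-4-(3-methylbut-3-en-1-yl)oxan-2-one (C15 epimers) | C#CC[C@](C)(O)[C@H]1C[C@@H](CCC(C)=C)C(C)C(=O)O1 | intermediate
14 | (3S,4R,6R)-6-[(2S)-2-hydroxypent-4-yn-2-yl]-3-methyl-4-(3-methylbut-3-en-1-yl)oxan-2-one | C#CC[C@](C)(O)[C@H]1C[C@@H](CCC(C)=C)[C@H](C)C(=O)O1 | intermediate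
15 | (3S,4R,6R)-3-methyl-4-(3-methylbut-3-en-1-yl)-6-[(2S)-2-(triethylsilyloxy)pent-4-yn-2-yl]oxan-2-one | C#CC[C@](C)(O[Si](CC)(CC)CC)[C@H]1C[C@@H](CCC(C)=C)[C@H](C)C(=O)O1 | intermediate
16 | (4S)-4-[(2R,4R,5S)-5-methyl-4-(3-methylbut-3-en-1-yl)-6-oxooxan-2-yl]-4-(triethylsilyloxy)pentanal | O=CCC[C@](C)(O[Si](CC)(CC)CC)[C@H]1C[C@@H](CCC(C)=C)[C@H](C)C(=O)O1 | intermediate
17 | hex-1-en-5-yne | C=CCCC#C | starting material
18 | 9-[(1Z)-2-iodohexa-1,5-dien-1-yl]-9-borabicyclo[3.3.1]nonane | I/C(CCC=C)=C\B1C2CCCC1CCC2 | intermediate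
19 | 2-iodohexa-1,5-diene | C=CCCC(I)=C | intermediate
20 | (3S,4R,6R)-6-[(2S)-5-hydroxy-6-methylidene-2-(triethylsilyloxy)dec-9-en-2-yl]-3-methyl-4-(3-methylbut-3-en-1-yl)oxan-2-one (C7 epimers) | C=CCCC(=C)C(O)CC[C@](C)(O[Si](CC)(CC)CC)[C@H]1C[C@@H](CCC(C)=C)[C@H](C)C(=O)O1 | intermediate
21 | (3S,4R,6R)-3-methyl-4-(3-methylbut-3-en-1-yl)-6-[(2S)-6-methylidene-5-oxo-2-(triethylsilyloxy)dec-9-en-2-yl]oxan-2-one | C=CCCC(=C)C(=O)CC[C@](C)(O[Si](CC)(CC)CC)[C@H]1C[C@@H](CCC(C)=C)[C@H](C)C(=O)O1 | intermediate
22 | (3S,4R,6R)-6-[(2S,5R)-5-hydroxy-6-methylidene-2-(triethylsilyloxy)dec-9-en-2-yl]-3-methyl-4-(3-methylbut-3-en-1-yl)oxan-2-one | C=CCCC(=C)[C@H](O)CC[C@](C)(O[Si](CC)(CC)CC)[C@H]1C[C@@H](CCC(C)=C)[C@H](C)C(=O)O1 | intermediate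
23 | (3S,4R,6R)-6-[(2S,5R)-2,5-dihydroxy-6-methylidenedec-9-en-2-yl]-3-methyl-4-(3-methylbut-3-en-1-yl)oxan-2-one | C=CCCC(=C)[C@H](O)CC[C@](C)(O)[C@H]1C[C@@H](CCC(C)=C)[C@H](C)C(=O)O1 | intermediate
24 | (1R,3R,4S,7R,11E,15S)-4,7-dihydroxycembra-8(19),11-dien-16,3-olide | C=C1CC/C=C(\C)CC[C@@H]2C[C@@H](OC(=O)[C@H]2C)[C@@](C)(O)CC[C@H]1O | intermediate
25 | (1R,3R,4S,7R,11S,12S,15S)-11,12-epoxy-4,7-dihydroxycembr-8(19)-en-16,3-olide (CNP0262409.1) | C=C1CC[C@@H]2O[C@@]2(C)CC[C@@H]2C[C@@H](OC(=O)[C@H]2C)[C@@](C)(O)CC[C@H]1O | target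

**Totals and risks**

Total step count: 18. Longest linear sequence: 17 steps (steps 1–11 and 13–18 from 1); step 12 is a one-step branch.

Steps most likely to fail:

1. Step 17 (ring-closing metathesis). Intermolecular metathesis through the unhindered C11 vinyl group may outrun closure onto the 1,1-disubstituted C12 olefin and give oligomers, and the E/Z ratio of the new trisubstituted olefin may erode. The fallback sets out from 16 and 19 and comes back at 24: the C11=C12 olefin is made first, intermolecularly, and the ring is closed afterwards at C7–C8. Cross-metathesis of the 1,1-disubstituted olefin of 16 with the vinyl group of 19 (3 equiv, Hoveyda–Grubbs II, CH2Cl2, 40 °C) should give the acyclic (E)-olefin aldehyde vinyl iodide F1, freed from its Z isomer on AgNO3–silica. An intramolecular Nozaki–Hiyama–Kishi reaction (CrCl2, cat. NiCl2, DMSO/THF, high dilution) should close the 14-membered ring to the C7-epimeric macrocyclic carbinols F2. Dess–Martin oxidation should give the macrocyclic enone F3, (S)-Me-CBS/catecholborane the (7R)-carbinol silyl ether F4, and HF·pyridine should then remove the silyl group to give 24.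

2. Step 11 (anti-Markovnikov hydration). Vinylidene formation next to the quaternary C4 may be slow, so that Markovnikov hydration to the methyl ketone, or silyl loss followed by cyclisation to the lactol, takes over. The fallback sets out from 15 and comes back at 16, replacing the catalytic hydration by stoichiometric hydroboration–oxidation. Dicyclohexylborane (1.05 equiv, THF, 0 °C; a terminal alkyne reacts faster than a 1,1-disubstituted alkene) should give the (E)-alkenyl dicyclohexylborane F5, and NaBO3·4H2O (THF/H2O, rt, lactone-compatible) should oxidise it to the aldehyde 16.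

3. Step 5 (mono-addition to the lactone). The tetrahedral adduct may collapse before the quench, so that a second equivalent adds (1,2 or 1,4) to the liberated enone, or the lactone may simply be enolised. The fallback sets out from 7 and comes back at 8, making the ketone in two stages through an amide that cannot over-add. MeNH(OMe)·HCl with i-PrMgCl (THF, −20 °C) should open 7 to the hydroxy Weinreb amide F6, and isopropenylmagnesium bromide (3 equiv, THF, 0 °C) should stop at the chelated adduct and release 8 on work-up.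

**Further compounds**

F1 | step 17 | (4S)-4-{(2R,4R,5S)-4-[(3E)-8-iodo-4-methylnona-3,8-dien-1-yl]-5-methyl-6-oxooxan-2-yl}-4-(triethylsilyloxy)pentanal | O=CCC[C@](C)(O[Si](CC)(CC)CC)[C@H]1C[C@@H](CC/C(C)=C/CCC(I)=C)[C@H](C)C(=O)O1
F2 | step 17 | (1R,3R,4S,11E,15S)-7-hydroxy-4-(triethylsilyloxy)cembra-8(19),11-dien-16,3-olide (C7 epimers) | C=C1CC/C=C(\C)CC[C@@H]2C[C@@H](OC(=O)[C@H]2C)[C@@](C)(O[Si](CC)(CC)CC)CCC1O
F3 | step 17 | (1R,3R,4S,11E,15S)-7-oxo-4-(triethylsilyloxy)cembra-8(19),11-dien-16,3-olide | C=C1CC/C=C(\C)CC[C@@H]2C[C@@H](OC(=O)[C@H]2C)[C@@](C)(O[Si](CC)(CC)CC)CCC1=O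
F4 | step 17 | (1R,3R,4S,7R,11E,15S)-7-hydroxy-4-(triethylsilyloxy)cembra-8(19),11-dien-16,3-olide | C=C1CC/C=C(\C)CC[C@@H]2C[C@@H](OC(=O)[C@H]2C)[C@@](C)(O[Si](CC)(CC)CC)CC[C@H]1O
F5 | step 11 | (3S,4R,6R)-6-[(2S,4E)-5-(dicyclohexylboranyl)-2-(triethylsilyloxy)pent-4-en-2-yl]-3-methyl-4-(3-methylbut-3-en-1-yl)oxan-2-one | B(C1CCCCC1)(C1CCCCC1)/C=C/C[C@](C)(O[Si](CC)(CC)CC)[C@H]1C[C@@H](CCC(C)=C)[C@H](C)C(=O)O1
F6 | step 5 | (3R)-3-(1-hydroxypropan-2-yl)-N-methoxy-N,6-dimethylhept-6-enamide | CON(C)C(=O)C[C@@H](CCC(C)=C)C(C)CO
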